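Trachelogenin is reached by tracing its butyrolactone ring (O1, C2, C3, C4, C5) back to a cyclobutanone. Without its two C3 substituents the lactone has one stereocentre, C4, and this carbon lies on the mirror plane of a prochiral 3-substituted cyclobutanone. A catalytic enantioselective Baeyer–Villiger oxidation therefore builds the lactone ring, the O1–C2 and O1–C5 bonds and the C4 configuration in one operation, driven by release of four-ring strain. The precursor is 3-(3,4-dimethoxybenzyl)cyclobutanone, obtained from methyl eugenol by dichloroketene cycloaddition and dechlorination. C3 is then elaborated by hydroxylation, O-benzylation and enolate benzylation anti to the C4 side chain, and hydrogenolysis ends the route.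

Key step: step 3

Remark (assumption): lactone 7 must be the (R)-enantiomer. C4 keeps this spatial arrangement to the end and is called (S) from compound 9 onward only because the CIP priorities change once C3 carries oxygen. The catalyst antipode that gives (R)-7 is assumed to be found by a small-scale test of both enantiomers.

Step 1
Reactants: 1 methyl eugenol; 2 trichloroacetyl chloride
Product: 4 rac-2,2-dichloro-3-(3,4-dimethoxybenzyl)cyclobutan-1-one, via dichloroketene 3 (not isolated)
Conditions: Zn–Cu couple, POCl3, Et2O, reflux, slow addition of 2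
Reagents that add atoms: none
Why: Zinc dehalogenates 2 to dichloroketene, which should undergo the thermal [2+2] ketene–alkene cycloaddition with the terminal alkene, the ketene carbonyl carbon bonding to the terminal CH2 so that CCl2 sits next to the substituted carbon; the one stereocentre forms racemic and disappears in step 2.

Step 2
Reactants: 4 rac-2,2-dichloro-3-(3,4-dimethoxybenzyl)cyclobutan-1-one
Product: 5 3-(3,4-dimethoxybenzyl)cyclobutan-1-one
Conditions: Zn dust, AcOH, rt → 60 °C
Reagents that add atoms: none
Why: Reductive dehalogenation of the α,α-dichloroketone through zinc enolates should replace both C–Cl bonds by C–H without reducing the ketone or touching the aryl ethers, giving the achiral, mirror-symmetric ketone.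

Step 3
Reactants: 5 3-(3,4-dimethoxybenzyl)cyclobutan-1-one
Product: 7 (R)-4-(3,4-dimethoxybenzyl)dihydrofuran-2(3H)-one, via Criegee adduct 6 (not isolated)
Conditions: chiral H8-BINOL phosphoric acid with 3,3'-di(pyren-1-yl) groups (10 mol %, antipode giving (R)-7), 30% aq H2O2 (1.5 equiv), CHCl3, −40 °C
Reagents that add atoms: hydrogen peroxide, OO
Why: The chiral phosphoric acid activates the strained ketone and hydrogen peroxide by hydrogen bonding, peroxide adds to the carbonyl group to give Criegee adduct 6, and the ring CH2 antiperiplanar to the O–O bond shifts from carbon to oxygen with loss of water (Baeyer–Villiger oxidation; the closest known reaction type is the catalytic asymmetric Baeyer–Villiger desymmetrisation of prochiral 3-substituted cyclobutanones). The five-membered lactone is not closed by a cyclisation but arises by a 1,2-shift ring expansion of the four-membered ring, with O1 inserted between the former carbonyl carbon (C2) and the migrating CH2 (C5). No bond to C4 is made or broken: its configuration follows only from which of the two enantiotopic CH2 groups migrates, and the chiral hydrogen-bonding pocket of the catalyst holding the Criegee adduct makes that choice. Enantiotopic group selection is the only selectivity needed, because both candidate migrating carbons are identical methylenes and the mirror plane of 5 through the carbonyl carbon, C3 and the benzyl group allows only one constitutional product. Ring strain makes the ketone reactive enough for aqueous H2O2 at low temperature, where the uncatalysed background reaction and oxidation of the dimethoxyarene should be negligible.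

Step 4
Reactants: 7 (R)-4-(3,4-dimethoxybenzyl)dihydrofuran-2(3H)-one
Product: 9 (3R,4S)-4-(3,4-dimethoxybenzyl)-3-hydroxydihydrofuran-2(3H)-one, via potassium enolate 8 (not isolated)
Conditions: KHMDS, THF, −78 °C; then 2-(phenylsulfonyl)-3-phenyloxaziridine, −78 °C; AcOH quench
Reagents that add atoms: 2-(phenylsulfonyl)-3-phenyloxaziridine (Davis oxaziridine), O=S(=O)(c1ccccc1)N1OC1c1ccccc1
Why: In this Davis enolate hydroxylation the oxaziridine should transfer electrophilic oxygen to C3 mainly on the face opposite the C4 benzyl group (trans, 3R); the C3 ratio is immaterial because C3 becomes planar again in step 7, and the non-acidic C4 centre is untouched.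

Step 5
Reactants: 9 (3R,4S)-4-(3,4-dimethoxybenzyl)-3-hydroxydihydrofuran-2(3H)-one
Product: 10 (3R,4S)-3-(benzyloxy)-4-(3,4-dimethoxybenzyl)dihydrofuran-2(3H)-one
Conditions: BnBr, Ag2O, cat. TBAI, CH2Cl2, rt, dark
Reagents that add atoms: benzyl bromide, BrCc1ccccc1
Why: Silver(I) oxide-promoted Williamson-type O-benzylation runs under essentially neutral conditions, so the secondary hydroxyl should be etherified without enolising or opening the lactone; no stereocentre is formed.

Step 6
Reactants: 11 4-(benzyloxy)-3-methoxybenzyl alcohol
Product: 12 4-(benzyloxy)-3-methoxybenzyl bromide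
Conditions: PBr3, Et2O, 0 °C; used freshly prepared
Reagents that add atoms: phosphorus tribromide, BrP(Br)Br
Why: Bromination of the primary benzylic alcohol through a bromophosphite and SN2 displacement by bromide is fast at 0 °C and should leave the aryl benzyl and methyl ethers intact.

Step 7
Reactants: 10 (3R,4S)-3-(benzyloxy)-4-(3,4-dimethoxybenzyl)dihydrofuran-2(3H)-one; 12 4-(benzyloxy)-3-methoxybenzyl bromide
Product: 14 (3S,4S)-3-(benzyloxy)-3-[4-(benzyloxy)-3-methoxybenzyl]-4-(3,4-dimethoxybenzyl)dihydrofuran-2(3H)-one, via lithium enolate 13 (not isolated)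
Conditions: LDA, THF, −78 °C; then 12, DMPU, −78 → −30 °C
Reagents that add atoms: none
Why: In this lactone enolate alkylation (SN2 on a reactive benzylic bromide) the planar α-benzyloxy enolate should be attacked on the face opposite the adjacent C4 benzyl group, so the new benzyl group enters trans to it and the benzyloxy group ends cis, setting the quaternary C3 as (S) under substrate control.

Step 8
Reactants: 14 (3S,4S)-3-(benzyloxy)-3-[4-(benzyloxy)-3-methoxybenzyl]-4-(3,4-dimethoxybenzyl)dihydrofuran-2(3H)-one
Product: 15 trachelogenin, (3S,4S)-4-(3,4-dimethoxybenzyl)-3-hydroxy-3-(4-hydroxy-3-methoxybenzyl)dihydrofuran-2(3H)-one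
Conditions: H2 (1 atm), 10% Pd/C, EtOAc–EtOH, rt
Reagents that add atoms: none
Why: Catalytic hydrogenolysis should cleave both PhCH2–O bonds (phenolic and tertiary alkyl benzyl ether) to free the phenol and the tertiary alcohol, while the lactone, the methyl ethers and both stereocentres, which carry neither a benzylic C–O bond nor an acidic hydrogen, are unaffected.

Compound list
1 | methyl eugenol (4-allyl-1,2-dimethoxybenzene) | COc1ccc(CC=C)cc1OC | starting material
2 | trichloroacetyl chloride | O=C(Cl)C(Cl)(Cl)Cl | starting material
3 | dichloroketene (not isolated) | ClC(Cl)=C=O | intermediate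
4 | rac-2,2-dichloro-3-(3,4-dimethoxybenzyl)cyclobutan-1-one | COc1ccc(CC2CC(=O)C2(Cl)Cl)cc1OC | intermediate
5 | 3-(3,4-dimethoxybenzyl)cyclobutan-1-one (achiral) | COc1ccc(CC2CC(=O)C2)cc1OC | intermediate
6 | Criegee adduct, 3-(3,4-dimethoxybenzyl)-1-hydroperoxycyclobutan-1-ol (not isolated) | COc1ccc(CC2CC(O)(OO)C2)cc1OC | intermediate
7 | (R)-4-(3,4-dimethoxybenzyl)dihydrofuran-2(3H)-one | O=C1OC[C@@H](C1)Cc2ccc(OC)c(OC)c2 | intermediate
8 | potassium (R)-4-(3,4-dimethoxybenzyl)-4,5-dihydrofuran-2-olate, enolate of 7 (not isolated) | [K+].[O-]C1=C[C@@H](Cc2ccc(OC)c(OC)c2)CO1 | intermediate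
9 | (3R,4S)-4-(3,4-dimethoxybenzyl)-3-hydroxydihydrofuran-2(3H)-one (OH trans to the C4 benzyl group) | O=C1OC[C@H](Cc2ccc(OC)c(OC)c2)[C@H]1O | intermediate
10 | (3R,4S)-3-(benzyloxy)-4-(3,4-dimethoxybenzyl)dihydrofuran-2(3H)-one | O=C1OC[C@H](Cc2ccc(OC)c(OC)c2)[C@H]1OCc3ccccc3 | intermediate
11 | 4-(benzyloxy)-3-methoxybenzyl alcohol | COc1cc(CO)ccc1OCc2ccccc2 | starting material
12 | 4-(benzyloxy)-3-methoxybenzyl bromide | COc1cc(CBr)ccc1OCc2ccccc2 | intermediate
13 | lithium (S)-3-(benzyloxy)-4-(3,4-dimethoxybenzyl)-4,5-dihydrofuran-2-olate, enolate of 10 (not isolated) | [Li+].[O-]C1=C(OCc2ccccc2)[C@@H](Cc3ccc(OC)c(OC)c3)CO1 | intermediate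
14 | (3S,4S)-3-(benzyloxy)-3-[4-(benzyloxy)-3-methoxybenzyl]-4-(3,4-dimethoxybenzyl)dihydrofuran-2(3H)-one (the two benzyl-type groups trans, benzyloxy cis to the C4 group) | COc1cc(C[C@@]2(OCc3ccccc3)C(=O)OC[C@@H]2Cc5ccc(OC)c(OC)c5)ccc1OCc4ccccc4 | intermediate
15 | trachelogenin, (3S,4S)-4-(3,4-dimethoxybenzyl)-3-hydroxy-3-(4-hydroxy-3-methoxybenzyl)dihydrofuran-2(3H)-one | COc1cc(C[C@@]2(O)C(=O)OC[C@@H]2Cc3ccc(OC)c(OC)c3)ccc1O | target

Total step count: 8
Longest linear sequence: 7 steps (1 → 4 → 5 → 7 → 9 → 10 → 14 → 15; step 6 is a one-step side branch)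

Steps most likely to fail

Step 3. The risk is insufficient discrimination between the two enantiotopic methylene groups. The group that distinguishes them is a flexible benzyl substituent remote from the reacting centre, and any uncatalysed background oxidation would erode the selectivity further. The fallback replaces asymmetric catalysis by resolution and sets out from 5. Oxidation with 30% H2O2 in AcOH at rt without a chiral catalyst should give the racemic lactone rac-4-(3,4-dimethoxybenzyl)dihydrofuran-2(3H)-one F1. Heating F1 with (S)-1-phenylethylamine (cat. 2-hydroxypyridine, toluene, 80 °C) should open the ring to two diastereomeric hydroxy amides, (R)-3-(3,4-dimethoxybenzyl)-4-hydroxy-N-[(S)-1-phenylethyl]butanamide F2 and (S)-3-(3,4-dimethoxybenzyl)-4-hydroxy-N-[(S)-1-phenylethyl]butanamide F3, to be separated by crystallisation or chromatography. Heating F2 in aqueous H2SO4–dioxane should release the amine through participation of the γ-hydroxyl and close the ring again; the stereocentre is β to the carbonyl and cannot epimerise. The fallback comes back to the route at 7.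

Step 7. The risk is slow or incomplete C-alkylation at the fully substituted enolate carbon, with competing decomposition of the labile electron-rich benzylic bromide, and loss of facial selectivity if the mixture has to be warmed. The fallback replaces the SN2 alkylation by an aldol addition followed by deoxygenation and sets out from 10. Enolate 13, generated as before, is treated at −78 °C with commercial 4-(benzyloxy)-3-methoxybenzaldehyde, a more reactive and more compact electrophile that should again add anti to the C4 group. This should give (3R,4S)-3-(benzyloxy)-3-{[4-(benzyloxy)-3-methoxyphenyl](hydroxy)methyl}-4-(3,4-dimethoxybenzyl)dihydrofuran-2(3H)-one F4 as a mixture of carbinol epimers, which is of no consequence. Hydrogenolysis of F4 (H2, Pd/C, AcOH, cat. HClO4) should remove the electron-rich benzylic hydroxyl together with both benzyl ethers, so the fallback comes back to the route at 15.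

Step 5. The risk is sluggish etherification of the hindered, weakly nucleophilic α-hydroxyl, leading to incomplete conversion or, under more forcing basic conditions, enolisation and degradation of the hydroxy lactone. The fallback omits the O-protecting group and sets out from 9. Double deprotonation with LDA (2.2 equiv, THF–DMPU, −78 °C) should give the dilithium alkoxide–enolate, dilithium (S)-4-(3,4-dimethoxybenzyl)-4,5-dihydrofuran-2,3-bis(olate) F5. C-Alkylation of F5 with 12 anti to the C4 group should give (3S,4S)-3-[4-(benzyloxy)-3-methoxybenzyl]-4-(3,4-dimethoxybenzyl)-3-hydroxydihydrofuran-2(3H)-one F6. Hydrogenolysis of the single phenolic benzyl ether (H2, Pd/C, EtOAc–EtOH) then comes back to the route at 15.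

Further compounds
F1 | step 3 | rac-4-(3,4-dimethoxybenzyl)dihydrofuran-2(3H)-one | O=C1OCC(C1)Cc2ccc(OC)c(OC)c2
F2 | step 3 | (R)-3-(3,4-dimethoxybenzyl)-4-hydroxy-N-[(S)-1-phenylethyl]butanamide | C[C@H](NC(=O)C[C@H](CO)Cc1ccc(OC)c(OC)c1)c2ccccc2
F3 | step 3 | (S)-3-(3,4-dimethoxybenzyl)-4-hydroxy-N-[(S)-1-phenylethyl]butanamide | C[C@H](NC(=O)C[C@@H](CO)Cc1ccc(OC)c(OC)c1)c2ccccc2
F4 | step 7 | (3R,4S)-3-(benzyloxy)-3-{[4-(benzyloxy)-3-methoxyphenyl](hydroxy)methyl}-4-(3,4-dimethoxybenzyl)dihydrofuran-2(3H)-one, carbinol epimers | COc1cc(C(O)[C@@]2(OCc3ccccc3)C(=O)OC[C@@H]2Cc5ccc(OC)c(OC)c5)ccc1OCc4ccccc4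
F5 | step 5 | dilithium (S)-4-(3,4-dimethoxybenzyl)-4,5-dihydrofuran-2,3-bis(olate) | [Li+].[Li+].[O-]C1=C([O-])[C@@H](Cc2ccc(OC)c(OC)c2)CO1
F6 | step 5 | (3S,4S)-3-[4-(benzyloxy)-3-methoxybenzyl]-4-(3,4-dimethoxybenzyl)-3-hydroxydihydrofuran-2(3H)-one | COc1cc(C[C@@]2(O)C(=O)OC[C@@H]2Cc3ccc(OC)c(OC)c3)ccc1OCc4ccccc4
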